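**Strategy**

The carbocycle of the target (C4a, C5, C6, C7, C8, C8a in chromene numbering) is a masked resorcinol: without the C5 prenyl group it is an arene whose C6 and C8 oxygens flank C7. The route therefore forms C5–C6 and C7–C8 together in a Danheiser benzannulation. A vinylketene, released by Wolff rearrangement of an acyclic diazo enone that already carries the 1,1-dimethylpropargyl ether, takes up ethoxyacetylene; 4π opening and 6π closure of the adduct give the pentasubstituted phenol. A propargyl Claisen cascade then closes the pyran, C7 is acylated, and a palladium-catalysed enantioselective dearomative prenylation sets the C5 quaternary centre last.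

Key step: step 3

Remark: the target is taken as the C6-keto, C8-enol tautomer written in the SMILES (its other triketone tautomers are the same compound), and its single stereocentre C5 is S.

**Route**

Step 1
Reactants: 1 2-methylbut-3-yn-2-ol; 2 pent-1-yn-3-one
Product: 3 (E)-1-[(2-methylbut-3-yn-2-yl)oxy]pent-1-en-3-one
Conditions: DABCO (10 mol %), CH2Cl2, 0 °C to rt
Reagents that add atoms: none
Why: amine-catalysed oxa-Michael addition of the tertiary propargylic alcohol to the terminal ynone, which should give the thermodynamically preferred E β-alkoxy enone.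

Step 2
Reactants: 3 (E)-1-[(2-methylbut-3-yn-2-yl)oxy]pent-1-en-3-one
Product: 5 (E)-4-diazo-1-[(2-methylbut-3-yn-2-yl)oxy]pent-1-en-3-one, via trifluoroacetyl diketone 4 (not isolated)
Conditions: LiN(SiMe3)2, THF, −78 °C; CF3CO2CH2CF3; aq HCl; then 4-acetamidobenzenesulfonyl azide, Et3N, H2O, MeCN, rt
Reagents that add atoms: 4-acetamidobenzenesulfonyl azide, CC(=O)Nc1ccc(cc1)S(=O)(=O)N=[N+]=[N-]; 2,2,2-trifluoroethyl trifluoroacetate, FC(F)(F)COC(=O)C(F)(F)F (its trifluoroacetyl group is held only by 4)
Why: detrifluoroacetylative (Regitz-type deacylative) diazo transfer, in which the kinetic enolate on the ethyl side is C-trifluoroacetylated and the activated methine then accepts the diazo group with loss of the trifluoroacetyl group; the enol ether and terminal alkyne should be inert.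

Step 3
Reactants: 5 (E)-4-diazo-1-[(2-methylbut-3-yn-2-yl)oxy]pent-1-en-3-one; 6 ethoxyacetylene
Product: 11 5-ethoxy-4-methyl-2-[(2-methylbut-3-yn-2-yl)oxy]phenol, via vinylketene 7 (not isolated), via vinylcyclobutenone 8 (not isolated), via dienylketene 9 (not isolated), via cyclohexadienone 10 (not isolated)
Conditions: hν (254 nm, Vycor), 6 (3 equiv), ClCH2CH2Cl, rt; then 80 °C
Reagents that add atoms: none
Why: Photochemical Wolff rearrangement of 5 (1,2-shift of the alkoxyvinyl group, loss of N2) should give vinylketene 7, whose ketene C=C undergoes [2+2] cycloaddition with ynol ether 6 to give 8, joining the ketene carbonyl carbon to the CH terminus of 6 (the future C8–C7 bond) and the methyl-bearing ketene carbon to the OEt-bearing carbon (the future C5–C6 bond). At 80 °C 8 opens reversibly by 4π electrocyclic ring opening to dienylketene 9, which closes to 10 and tautomerizes to phenol 11. The closest known reaction is the Danheiser benzannulation in its diazo ketone (photo-Wolff) version with an alkoxyacetylene, which gives resorcinol monoethers with this regiochemistry. The only ring closed is the carbocycle, by disrotatory 6π electrocyclization of 9 between the ketene carbon and the alkoxy-bearing diene terminus (re-forming C8–C8a), a net [4+2] of a four-carbon vinylketene and a two-carbon alkyne. No stereocentre is created, since those of 8 and 10 are lost on aromatization. The step needs regioselectivity in the [2+2], secured by the polarization of 6, and chemoselectivity over the tethered terminal alkyne and over [3,3] shift of the propargyl vinyl ether, secured by the far higher ketenophilicity of 6 in excess and by staying at or below 80 °C.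

Step 4
Reactants: 11 5-ethoxy-4-methyl-2-[(2-methylbut-3-yn-2-yl)oxy]phenol
Product: 15 6-ethoxy-2,2,5-trimethyl-2H-chromen-8-ol, via allenyl dienone 12 (not isolated), via allenylphenol 13 (not isolated), via quinone methide 14 (not isolated)
Conditions: o-xylene, 140 °C
Reagents that add atoms: none
Why: aromatic propargyl Claisen rearrangement to the only unsubstituted ortho carbon (C4a), enolization, [1,5]-hydrogen shift and oxa-6π electrocyclization, the classical chromene synthesis from aryl 1,1-dimethylpropargyl ethers.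

Step 5
Reactants: 15 6-ethoxy-2,2,5-trimethyl-2H-chromen-8-ol
Product: 16 6-ethoxy-8-(methoxymethoxy)-2,2,5-trimethyl-2H-chromene
Conditions: NaH, chloromethyl methyl ether, THF, 0 °C to rt
Reagents that add atoms: chloromethyl methyl ether, COCCl
Why: Williamson O-alkylation of the sodium phenoxide, which protects O8 and installs a directing group for metalation.

Step 6
Reactants: 16 6-ethoxy-8-(methoxymethoxy)-2,2,5-trimethyl-2H-chromene; 17 N-methoxy-N-methyl-3-phenylpropanamide
Product: 20 1-[6-ethoxy-8-(methoxymethoxy)-2,2,5-trimethyl-2H-chromen-7-yl]-3-phenylpropan-1-one, via aryllithium 18 (not isolated), via lithium hemiaminal adduct 19 (not isolated)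
Conditions: n-BuLi, THF, −20 to 0 °C; then 17, −78 °C to rt; aq NH4Cl
Reagents that add atoms: none
Why: directed ortho-metalation at C7, the only ring C–H and flanked by the cooperating OMOM and OEt groups, followed by Weinreb amide acylation, in which the chelated adduct 19 should prevent over-addition.

Step 7
Reactants: 20 1-[6-ethoxy-8-(methoxymethoxy)-2,2,5-trimethyl-2H-chromen-7-yl]-3-phenylpropan-1-one
Product: 21 1-(6,8-dihydroxy-2,2,5-trimethyl-2H-chromen-7-yl)-3-phenylpropan-1-one
Conditions: BCl3 (3 equiv), CH2Cl2, −78 to −20 °C; then H2O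
Reagents that add atoms: none
Why: Lewis-acid ether cleavage, in which BCl3 removes the MOM acetal and, through chelation to the C7 ketone, the ortho ethyl ether, at low temperature to spare the chromene.

Step 8
Reactants: 21 1-(6,8-dihydroxy-2,2,5-trimethyl-2H-chromen-7-yl)-3-phenylpropan-1-one; 22 3-methylbut-2-en-1-yl acetate (prenyl acetate)
Product: 23 (5S)-8-hydroxy-2,2,5-trimethyl-5-(3-methylbut-2-en-1-yl)-7-(3-phenylpropanoyl)-2H-chromen-6(5H)-one
Conditions: Pd2(dba)3·CHCl3 (2.5 mol %), (R,R)-DACH-phenyl ligand N,N'-[(1R,2R)-cyclohexane-1,2-diyl]bis[2-(diphenylphosphanyl)benzamide] (7.5 mol %), Et3N, 22 (1.05 equiv), degassed CH2Cl2, 0 °C to rt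
Reagents that add atoms: none
Why: palladium-catalysed asymmetric allylic alkylation (Tsuji–Trost) in dearomative mode, in which the phenoxide of 21 should attack the π-prenyl palladium at its CH2 terminus through C5 (ortho to O6, para to O8, not acyl-bearing) while O-allylation stays reversible, the chiral ligand pocket choosing the face of the planar nucleophile and so setting C5; the sense of induction cannot be predicted with confidence for this nucleophile, so the (R,R) ligand is the working choice and its (S,S) antipode is used if the first run shows the opposite sense.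

**Compound list**

1 | 2-methylbut-3-yn-2-ol | CC(C)(O)C#C | starting material
2 | pent-1-yn-3-one | CCC(=O)C#C | starting material
3 | (E)-1-[(2-methylbut-3-yn-2-yl)oxy]pent-1-en-3-one | CCC(=O)/C=C/OC(C)(C)C#C | intermediate
4 | (E)-1,1,1-trifluoro-3-methyl-6-[(2-methylbut-3-yn-2-yl)oxy]hex-5-ene-2,4-dione (racemic, not isolated) | CC(C(=O)C(F)(F)F)C(=O)/C=C/OC(C)(C)C#C | intermediate
5 | (E)-4-diazo-1-[(2-methylbut-3-yn-2-yl)oxy]pent-1-en-3-one | CC(=[N+]=[N-])C(=O)/C=C/OC(C)(C)C#C | intermediate
6 | ethoxyacetylene | CCOC#C | starting material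
7 | (E)-2-methyl-4-[(2-methylbut-3-yn-2-yl)oxy]buta-1,3-dien-1-one (vinylketene, not isolated) | CC(=C=O)/C=C/OC(C)(C)C#C | intermediate
8 | 3-ethoxy-4-methyl-4-{(E)-2-[(2-methylbut-3-yn-2-yl)oxy]ethenyl}cyclobut-2-en-1-one (racemic, not isolated) | CCOC1=CC(=O)C1(C)/C=C/OC(C)(C)C#C | intermediate
9 | 3-ethoxy-4-methyl-6-[(2-methylbut-3-yn-2-yl)oxy]hexa-1,3,5-trien-1-one (dienylketene, not isolated) | CCOC(C=C=O)=C(C)/C=C/OC(C)(C)C#C | intermediate
10 | 3-ethoxy-4-methyl-6-[(2-methylbut-3-yn-2-yl)oxy]cyclohexa-2,4-dien-1-one (racemic, not isolated) | CCOC1=CC(=O)C(OC(C)(C)C#C)C=C1C | intermediate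
11 | 5-ethoxy-4-methyl-2-[(2-methylbut-3-yn-2-yl)oxy]phenol | CCOc1cc(O)c(OC(C)(C)C#C)cc1C | intermediate
12 | 4-ethoxy-2-hydroxy-5-methyl-6-(3-methylbuta-1,2-dien-1-yl)cyclohexa-2,4-dien-1-one (racemic, not isolated) | CCOC1=C(C)C(C=C=C(C)C)C(=O)C(O)=C1 | intermediate
13 | 5-ethoxy-4-methyl-3-(3-methylbuta-1,2-dien-1-yl)benzene-1,2-diol (not isolated) | CCOc1cc(O)c(O)c(C=C=C(C)C)c1C | intermediate
14 | 4-ethoxy-2-hydroxy-5-methyl-6-(3-methylbut-2-en-1-ylidene)cyclohexa-2,4-dien-1-one (not isolated) | CCOC1=C(C)C(=CC=C(C)C)C(=O)C(O)=C1 | intermediate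
15 | 6-ethoxy-2,2,5-trimethyl-2H-chromen-8-ol | CCOc1cc(O)c2OC(C)(C)C=Cc2c1C | intermediate
16 | 6-ethoxy-8-(methoxymethoxy)-2,2,5-trimethyl-2H-chromene | CCOc1cc(OCOC)c2OC(C)(C)C=Cc2c1C | intermediate
17 | N-methoxy-N-methyl-3-phenylpropanamide | CON(C)C(=O)CCc1ccccc1 | starting material
18 | [6-ethoxy-8-(methoxymethoxy)-2,2,5-trimethyl-2H-chromen-7-yl]lithium (not isolated) | CCOc1c(C)c2C=CC(C)(C)Oc2c(OCOC)c1[Li] | intermediate
19 | lithium 1-[6-ethoxy-8-(methoxymethoxy)-2,2,5-trimethyl-2H-chromen-7-yl]-1-[methoxy(methyl)amino]-3-phenylpropan-1-olate (not isolated) | CCOc1c(C)c2C=CC(C)(C)Oc2c(OCOC)c1C(O[Li])(CCc3ccccc3)N(C)OC | intermediate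
20 | 1-[6-ethoxy-8-(methoxymethoxy)-2,2,5-trimethyl-2H-chromen-7-yl]-3-phenylpropan-1-one | CCOc1c(C)c2C=CC(C)(C)Oc2c(OCOC)c1C(=O)CCc3ccccc3 | intermediate
21 | 1-(6,8-dihydroxy-2,2,5-trimethyl-2H-chromen-7-yl)-3-phenylpropan-1-one | Cc1c(O)c(C(=O)CCc2ccccc2)c(O)c2OC(C)(C)C=Cc12 | intermediate
22 | 3-methylbut-2-en-1-yl acetate | CC(=O)OCC=C(C)C | starting material
23 | (5S)-8-hydroxy-2,2,5-trimethyl-5-(3-methylbut-2-en-1-yl)-7-(3-phenylpropanoyl)-2H-chromen-6(5H)-one | CC(C)=CC[C@]1(C)C(=O)C(C(=O)CCc2ccccc2)=C(O)C2=C1C=CC(C)(C)O2 | target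

**Totals and risks**

Total step count: 8. Longest linear sequence: 8 steps (1 and 2 to 23).

Steps most likely to fail:

1. Step 3. The photogenerated ketene may be diverted before it meets the ynol ether, either by [3,3] shift of the propargyl vinyl ether unit on warming or by photochemical E/Z isomerization followed by intramolecular trapping, so that the benzannulation becomes inefficient. The fallback keeps the same benzannulation and the same two bonds but brings the pyran carbons in afterwards. It sets out from 2: DABCO-catalysed addition of benzyl alcohol should give (E)-1-(benzyloxy)pent-1-en-3-one F1, and the diazo transfer of step 2 then gives (E)-1-(benzyloxy)-4-diazopent-1-en-3-one F2. Photolysis with 6 and heating at 80 °C gives 2-(benzyloxy)-5-ethoxy-4-methylphenol F3, and NaH with chloromethyl methyl ether gives 1-(benzyloxy)-4-ethoxy-2-(methoxymethoxy)-5-methylbenzene F4. Hydrogenolysis (H2, Pd/C, EtOAc) frees 4-ethoxy-2-(methoxymethoxy)-5-methylphenol F5. Alkylation with 3-chloro-3-methylbut-1-yne (K2CO3, KI, catalytic CuI, acetone) gives 1-ethoxy-5-(methoxymethoxy)-2-methyl-4-[(2-methylbut-3-yn-2-yl)oxy]benzene F6, and heating in o-xylene at 140 °C closes the chromene. The fallback comes back to the route at 16.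

2. Step 8. Facial discrimination of the planar phenoxide in the outer-sphere attack on the π-prenyl palladium may be poor, or attack through oxygen or at the substituted allyl terminus may compete. The fallback replaces catalytic induction by resolution and sets out from 21: base-mediated dearomative C-prenylation (prenyl bromide, NaOMe, MeOH, 0 °C) should give racemic 8-hydroxy-2,2,5-trimethyl-5-(3-methylbut-2-en-1-yl)-7-(3-phenylpropanoyl)-2H-chromen-6(5H)-one F7. Its enantiomers are separated by preparative chromatography on a chiral stationary phase, and the fallback comes back at 23.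

3. Step 7. The Lewis acid may ionize the allylic tertiary C2–O1 bond or add HCl across the chromene alkene while the ethers are being cleaved. The fallback avoids BCl3 by carrying the ethyl group through the dearomatization, and sets out from 20: dilute HCl in MeOH/THF at 40 °C removes only the MOM group to give 1-(6-ethoxy-8-hydroxy-2,2,5-trimethyl-2H-chromen-7-yl)-3-phenylpropan-1-one F8. The conditions of step 8 then prenylate C5 para to the O8 phenoxide to give (5S)-6-ethoxy-2,2,5-trimethyl-5-(3-methylbut-2-en-1-yl)-7-(3-phenylpropanoyl)-2H-chromen-8(5H)-one F9. Hydrolysis of this doubly activated vinylogous ester (LiOH, THF/H2O, then dilute acid) comes back to the route at 23.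

Further compounds
F1 | step 3 | (E)-1-(benzyloxy)pent-1-en-3-one | CCC(=O)/C=C/OCc1ccccc1
F2 | step 3 | (E)-1-(benzyloxy)-4-diazopent-1-en-3-one | CC(=[N+]=[N-])C(=O)/C=C/OCc1ccccc1
F3 | step 3 | 2-(benzyloxy)-5-ethoxy-4-methylphenol | CCOc1cc(O)c(OCc2ccccc2)cc1C
F4 | step 3 | 1-(benzyloxy)-4-ethoxy-2-(methoxymethoxy)-5-methylbenzene | CCOc1cc(OCOC)c(OCc2ccccc2)cc1C
F5 | step 3 | 4-ethoxy-2-(methoxymethoxy)-5-methylphenol | CCOc1cc(OCOC)c(O)cc1C
F6 | step 3 | 1-ethoxy-5-(methoxymethoxy)-2-methyl-4-[(2-methylbut-3-yn-2-yl)oxy]benzene | CCOc1cc(OCOC)c(OC(C)(C)C#C)cc1C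
F7 | step 8 | racemic 8-hydroxy-2,2,5-trimethyl-5-(3-methylbut-2-en-1-yl)-7-(3-phenylpropanoyl)-2H-chromen-6(5H)-one | CC(C)=CCC1(C)C(=O)C(C(=O)CCc2ccccc2)=C(O)C2=C1C=CC(C)(C)O2
F8 | step 7 | 1-(6-ethoxy-8-hydroxy-2,2,5-trimethyl-2H-chromen-7-yl)-3-phenylpropan-1-one | CCOc1c(C)c2C=CC(C)(C)Oc2c(O)c1C(=O)CCc3ccccc3
F9 | step 7 | (5S)-6-ethoxy-2,2,5-trimethyl-5-(3-methylbut-2-en-1-yl)-7-(3-phenylpropanoyl)-2H-chromen-8(5H)-one | CC(C)=CC[C@]1(C)C(OCC)=C(C(=O)CCc2ccccc2)C(=O)C2=C1C=CC(C)(C)O2
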